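## The problem

The target is made of two flavanones joined by one bond between the sp3 carbon C3 of unit 1 (the unit with the 4-hydroxyphenyl group) and the aromatic carbon C8 of unit 2 (the unit with the 4-methoxyphenyl group). A fully substituted, tri-oxygenated benzene ring therefore sits on a ring carbon that is also flanked by a ketone and by an aryl-bearing stereocentre. Three stereocentres are needed: C2 (R) and C3 (S) of unit 1, which are trans, and C2 (S) of unit 2. C3 of unit 1 is alpha to the C4 ketone and relaxes to the trans arrangement, so only C2 of unit 1 needs an external source of chirality. C2 of unit 2 is separated from unit 1 by the rotating C3–C8 bond, cannot be expected to feel it, and needs a second, independent source. Ring C of a flavanone opens to the chalcone by retro-oxa-Michael reaction once C3 is deprotonated, which would erase C2 of unit 1, so strong base is excluded once that centre exists. A free phenol ortho to the C3–C8 bond and next to the C4 ketone can cyclodehydrate to a benzofuran under strong acid, the phloroglucinol rings are easily attacked by electrophiles and oxidants, and five phenols must be freed at the end beside one methyl ether. The enabling feature lies in ring C of unit 2: O1 and C4 are ortho substituents of phloroglucinol ring A, and C2–C3 with its aryl group is a 4-methoxystyrene. An ortho-hydroxybenzyl alcohol on that ring is a latent ortho-quinone methide that can take up the styrene across O1–C2 and C3–C4, and with only the oxygen beside the hydroxymethyl group free it can close only to the 8-linked chroman.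

## Retrosynthesis

**Benzyl ethers.** Target 23 is traced to its pentabenzyl ether 22 by cutting five O–benzyl bonds. Benzyl is the one group that survives acid, oxidant and organometallic steps and leaves the methyl ether untouched under hydrogenolysis. The forward step only has to spare the benzylic C2–O bonds of the two flavanones.

**C4 carbonyl of unit 2.** The carbonyl oxygen at C4 of unit 2 is removed, via alcohol 21, to give flavan 20. This is preferred to carrying the oxygen through the ring-forming step, because a methide carbon without a substituent gives the most stabilised and least hindered quinone methide. The forward reaction must oxidise one benzylic CH2 on a ring with three oxygen donors without touching the benzyl ethers.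

**Ring C of unit 2 (key cut).** O1–C2 and C3–C4 of unit 2 are cut together, giving ortho-hydroxybenzyl alcohol 17 and 4-methoxystyrene 18. Cutting only O1–C2 (oxa-Michael of a chalcone) would need a second acyl group on an already crowded ring and offers no reliable handle on C2. The two-bond cut removes a ring, a stereocentre and a whole aryl group at once and leaves the complete unit 1 as a spectator. The forward step must set C2 (S) by catalyst control and beat self-condensation of the quinone methide 19.

**Hydroxymethyl carbon.** The C4–C4a bond of unit 2 is cut next, through cyclic boronate 16 back to phenol 15. A phenol-directed ortho-hydroxymethylation is chosen over formylation and reduction because it needs neither base nor hydride next to the base-labile, ketone-bearing unit 1. Regiochemistry follows from the single free ortho position.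

**The bond between the units.** The aryl–C3 bond is cut to give the 3-carboxylated flavanone 7 and stannane 11, with the tetravalent-lead aryl 12 as the actual coupling partner. The quaternary ester 13 and its acid 14 are the intermediates. Palladium-catalysed enolate arylation would need strong base that opens ring C, and a deoxybenzoin condensation would give racemic material. Aryllead ligand coupling forms hindered aryl–C(sp3) bonds under pyridine. Once C3 is quaternary the ring cannot open, and the ester then leaves as CO2 while C3 settles trans to C2.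

**Ring C of unit 1.** O1–C2 is cut by a retro-oxa-Michael step to alkylidene 6, and C2=C3 by a retro-Knoevenagel step to β-keto ester 4 and aldehyde 5. The same ester that later activates C3 makes the alkylidene doubly activated, which is what allows a bifunctional thiourea to close the ring enantioselectively. A plain chalcone has no such handle. The forward step must set C2 (R).

**Building blocks.** Ester 4 comes from acetophenone 2 by C-acylation (via dianion 3), and 2 from the trihydroxyacetophenone 1 by selective dibenzylation. Stannane 11 comes from the methoxymethyl ether 9 of phenol 8 by directed lithiation (aryllithium 10). The methoxymethyl group marks the one oxygen that must be free in 15 and 17, so no later desymmetrisation is needed.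

## Roads not taken

**Alternative 1:** The cut is through C4–C4a and C8a–O1 of unit 1. In the forward sense, a fluoride-released aryne from silyl triflate A2 inserts into the carboxyl group of the diarylacrylic acid A1 (O-arylation, then acyl shift to the ortho carbanion) and gives the hydroxy chalcone A3.
- Merits: all carbons of unit 1 are assembled in one convergent step, A1 is a simple condensation product of an arylacetic acid with 5, and the 3-benzyloxy group of the aryne fixes the regiochemistry.
- Weak points: the acyl shift must pass through a strained intermediate at a carbonyl flanked by a 2,6-disubstituted aryl group, so aryl ester by-products are likely. A3 has neither ring nor stereocentre, and its closure is an oxa-Michael addition on an α-aryl chalcone without a second activating group, for which enantioselective catalysis is not established. The symmetric bis(methoxymethyl) ring must later be desymmetrised under base on a base-labile flavanone.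
- Comparison: this road reaches the carbon skeleton of unit 1 in fewer steps than steps 1–4 and 7–8. The chosen plan sets against that a ring closure made catalysable by the ester in 6, an aryl ring that arrives already differentiated in 11, and no base after C2 exists.

**Alternative 2:** The cut is through C8–C8a and C6–C7 of ring A of unit 2. Thermal benzannulation of the chromenyl siloxyalkyne A4 with cyclobutenone A5 (vinylketene, [2+2], ring opening, 6π closure) gives phenol A6.
- Merits: the crowded arene is grown around the existing C3–C8 bond, so no hindered aryl–C(sp3) coupling is needed. The three oxygens emerge differentiated by construction, which is better than the lithiation of 9, where two similar positions must be told apart.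
- Weak points: A4 carries a C2 stereocentre on a 2H-chromene that can racemise by reversible electrocyclic ring opening at benzannulation temperatures, and it is a long, sensitive substrate. After the annulation, C3=C4 of unit 1 must be hydrated to the trans ketone although the alkene is benzylic at both ends. The ethyl ether must be cleaved beside the methyl ether of ring B, and ring C of unit 2 is still to be built.
- Comparison: on oxygen differentiation this road is superior. The chosen plan is shorter, keeps unit 1 at the ketone level throughout and never heats a labile stereocentre.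

**Alternative 3:** The cut is through C3–C4 and O1–C2 of unit 1 at the flavan level. An enamine of arylacetaldehyde A7, formed with a prolinol silyl ether catalyst, adds to the quinone methide released from sulfone A8, and the aldehyde closes to lactol A9 with C3 defined.
- Merits: the reaction class is well established with high enantioselectivity, needs no metal for the aryl–C3 bond, and uses the same type of intermediate as the chosen key step.
- Weak points: an arylacetaldehyde with two ortho substituents gives a hindered, conjugated enamine, and the α-aryl centre of A9 can epimerise through the open aldehyde. The C2 aryl group must still be added to the lactol, and C4 must then be oxidised next to an aryl-bearing C3, where elimination to the 3-arylchromene is favoured. Chirality is first stored at the centre that becomes epimerisable in the flavanone and must be relayed to C2 before oxidation.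
- Comparison: its asymmetric step probably has the broader precedent for high selectivity than the thiourea closure of 6. The chosen plan sets against that the correct oxidation level of unit 1 from the start, chirality stored at the robust C2, and only one benzylic oxidation in the whole route.

Key step: step 11

Remark: the sense of induction of the cinchona thiourea (step 4) and of the phosphoramide (step 11) is checked in a trial; each catalyst is used as the pseudoenantiomer or enantiomer that delivers the drawn configuration.

Remark: compounds 1, 5, 8 and 18 are taken as catalogue compounds.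

## Route

Step 1
Reactants: 1 1-(2,4,6-trihydroxyphenyl)ethanone
Product: 2 1-[2,4-bis(benzyloxy)-6-hydroxyphenyl]ethanone
Conditions: BnBr (2.05 equiv), K2CO3 (2.2 equiv), DMF, 0 → 23 °C
Reagents that add atoms: benzyl bromide, BrCc1ccccc1
Why: Williamson etherification; the hydroxyl hydrogen-bonded to the acetyl carbonyl is the least nucleophilic of the three and stays free with two equivalents of halide, the usual selectivity for acylphloroglucinols.

Step 2
Reactants: 2 1-[2,4-bis(benzyloxy)-6-hydroxyphenyl]ethanone
Product: 4 tert-butyl 3-[2,4-bis(benzyloxy)-6-hydroxyphenyl]-3-oxopropanoate, via dilithium dianion 3 (not isolated)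
Conditions: LiN(SiMe3)2 (3.3 equiv), THF, −78 °C; Boc2O (1.1 equiv), −78 → −20 °C; aq NH4Cl
Reagents that add atoms: di-tert-butyl dicarbonate, CC(C)(C)OC(=O)OC(=O)OC(C)(C)C
Why: Claisen-type C-acylation of the ketone enolate within the phenoxide–enolate dianion; the product stays as its enolate until the quench, and the tert-butyl ester does not lactonise to the 4-hydroxycoumarin as smaller esters do.

Step 3
Reactants: 4 tert-butyl 3-[2,4-bis(benzyloxy)-6-hydroxyphenyl]-3-oxopropanoate; 5 4-(benzyloxy)benzaldehyde
Product: 6 tert-butyl 2-[2,4-bis(benzyloxy)-6-hydroxybenzoyl]-3-[4-(benzyloxy)phenyl]prop-2-enoate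
Conditions: piperidine (0.1 equiv), AcOH (0.1 equiv), 4 Å MS, benzene, 23 → 50 °C
Reagents that add atoms: none
Why: Knoevenagel condensation under buffered iminium catalysis; the hydrogen-bonded phenol should not add to the alkylidene without a stronger base, and both alkene isomers (an E/Z mixture is expected) lead to the same ring.

Step 4
Reactants: 6 tert-butyl 2-[2,4-bis(benzyloxy)-6-hydroxybenzoyl]-3-[4-(benzyloxy)phenyl]prop-2-enoate
Product: 7 tert-butyl (2R)-5,7-bis(benzyloxy)-2-[4-(benzyloxy)phenyl]-4-oxochromane-3-carboxylate
Conditions: quinidine- or quinine-derived 3,5-bis(trifluoromethyl)phenyl thiourea (10 mol %, pseudoenantiomer giving 2R), toluene, −25 °C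
Reagents that add atoms: none
Why: Enantioselective intramolecular oxa-Michael addition (6-endo-trig) under bifunctional thiourea–tertiary amine catalysis, the established entry to 3-carboxyflavanones; the thiourea binds the β-keto ester and the quinuclidine delivers the phenol to one face of the alkylidene, setting C2 (R). C3 remains mobile (epimers and enol) and is fixed in step 8.

Step 5
Reactants: 8 3,5-bis(benzyloxy)phenol
Product: 9 1,3-bis(benzyloxy)-5-(methoxymethoxy)benzene
Conditions: NaH, MOMCl, THF/DMF, 0 → 23 °C
Reagents that add atoms: chloromethyl methyl ether, COCCl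
Why: O-alkylation of the phenoxide (Williamson type); the methoxymethyl ether marks the one oxygen that must be free later and is the directing group for step 6.

Step 6
Reactants: 9 1,3-bis(benzyloxy)-5-(methoxymethoxy)benzene
Product: 11 tributyl[2,4-bis(benzyloxy)-6-(methoxymethoxy)phenyl]stannane, via aryllithium 10 (not isolated)
Conditions: n-BuLi (1.1 equiv), THF, 0 °C; Bu3SnCl, −78 → 23 °C
Reagents that add atoms: tributyltin chloride, CCCC[Sn](Cl)(CCCC)CCCC
Why: Directed ortho-metalation; the chelating methoxymethoxy group together with the neighbouring benzyloxy group should acidify the position between them more than the position between the two benzyl ethers, and the aryllithium is trapped as the stannane.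

Step 7
Reactants: 7 tert-butyl (2R)-5,7-bis(benzyloxy)-2-[4-(benzyloxy)phenyl]-4-oxochromane-3-carboxylate; 11 tributyl[2,4-bis(benzyloxy)-6-(methoxymethoxy)phenyl]stannane
Product: 13 tert-butyl (2S,3R)-5,7-bis(benzyloxy)-3-[2,4-bis(benzyloxy)-6-(methoxymethoxy)phenyl]-2-[4-(benzyloxy)phenyl]-4-oxochromane-3-carboxylate, via aryllead triacetate 12 (not isolated)
Conditions: 11 (1.3 equiv), Pb(OAc)4, Hg(OAc)2 (5 mol %), CHCl3, 40 °C; then 7, pyridine (3 equiv), CHCl3, 40 °C
Reagents that add atoms: none
Why: Tin–lead exchange followed by Pinhey arylation; the tetravalent-lead aryl takes up the enol of the β-keto ester and ligand coupling forms the hindered aryl–C3 bond, a reaction known to tolerate two ortho alkoxy groups and to build quaternary centres on 3-alkoxycarbonylchromanones. The aryl group should enter anti to the C2 aryl (the descriptors change only because of the ester; the C3 configuration is erased in step 8), and once C3 is quaternary ring C can no longer open, so C2 is locked.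

Step 8
Reactants: 13 tert-butyl (2S,3R)-5,7-bis(benzyloxy)-3-[2,4-bis(benzyloxy)-6-(methoxymethoxy)phenyl]-2-[4-(benzyloxy)phenyl]-4-oxochromane-3-carboxylate
Product: 15 (2R,3S)-5,7-bis(benzyloxy)-3-[2,4-bis(benzyloxy)-6-hydroxyphenyl]-2-[4-(benzyloxy)phenyl]chroman-4-one, via beta-keto acid 14 (not isolated)
Conditions: HCl (4 M in 1,4-dioxane), MeOH (10 equiv), 0 → 40 °C
Reagents that add atoms: none
Why: Acidolysis removes the methoxymethyl group (trapped by methanol) and the tert-butyl ester; the β-keto acid loses CO2 and the enol is protonated to the more stable trans flavanone, so C3 (S) follows from C2 (R). Exposure is kept short and cool because the freed phenol beside the ketone could cyclodehydrate under stronger acid.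

Step 9
Reactants: 15 (2R,3S)-5,7-bis(benzyloxy)-3-[2,4-bis(benzyloxy)-6-hydroxyphenyl]-2-[4-(benzyloxy)phenyl]chroman-4-one
Product: 16 (2R,3S)-5,7-bis(benzyloxy)-3-[5,7-bis(benzyloxy)-2-phenyl-4H-1,3,2-benzodioxaborinin-8-yl]-2-[4-(benzyloxy)phenyl]chroman-4-one
Conditions: PhB(OH)2 (1.3 equiv), (CH2O)n (3 equiv), EtCO2H (0.2 equiv), 4 Å MS, toluene, 90 °C
Reagents that add atoms: phenylboronic acid, OB(O)c1ccccc1; paraformaldehyde (formaldehyde units), C=O
Why: Nagata ortho-hydroxymethylation; the aryl borate delivers formaldehyde to the only free position ortho to the phenol through a six-membered transition state and stores the product as the cyclic boronate, so no base is involved and a second hydroxymethylation is blocked.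

Step 10
Reactants: 16 (2R,3S)-5,7-bis(benzyloxy)-3-[5,7-bis(benzyloxy)-2-phenyl-4H-1,3,2-benzodioxaborinin-8-yl]-2-[4-(benzyloxy)phenyl]chroman-4-one
Product: 17 (2R,3S)-5,7-bis(benzyloxy)-3-[4,6-bis(benzyloxy)-2-hydroxy-3-(hydroxymethyl)phenyl]-2-[4-(benzyloxy)phenyl]chroman-4-one
Conditions: 30% aq H2O2, THF, pH 7 buffer, 0 → 23 °C
Reagents that add atoms: none
Why: Oxidative cleavage of the B–phenyl bond and hydrolysis of the resulting borate release the ortho-hydroxybenzyl alcohol under neutral conditions, so the ketone of unit 1 meets neither hydride nor base. The acid-sensitive diol is used at once.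

Step 11
Reactants: 17 (2R,3S)-5,7-bis(benzyloxy)-3-[4,6-bis(benzyloxy)-2-hydroxy-3-(hydroxymethyl)phenyl]-2-[4-(benzyloxy)phenyl]chroman-4-one; 18 4-methoxystyrene
Product: 20 (2R,3S)-5,7-bis(benzyloxy)-3-[(2S)-5,7-bis(benzyloxy)-2-(4-methoxyphenyl)chroman-8-yl]-2-[4-(benzyloxy)phenyl]chroman-4-one, via ortho-quinone methide 19 (not isolated)
Conditions: 3,3'-bis(2,4,6-triisopropylphenyl)-1,1'-binaphthyl-2,2'-diyl N-triflylphosphoramide (10 mol %, enantiomer giving 2S in unit 2), 18 (5 equiv), 4 Å MS, CH2Cl2, −50 °C
Reagents that add atoms: none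
Why: The acid ionises the 2,4,6-trioxygenated benzylic alcohol to ortho-quinone methide 19, which stays hydrogen-bonded or ion-paired to the chiral phosphoramide. The terminal CH2 of 18 attacks the methide carbon (C3–C4 of unit 2) and the phenolic oxygen, still held by the catalyst, closes on the developing 4-methoxybenzylic cation (O1–C2), an asynchronous inverse-demand hetero-[4+2] cycloaddition. The closest known reaction is the chiral phosphoric acid or N-triflylphosphoramide catalysed cycloaddition of ortho-quinone methides, made in situ from ortho-hydroxybenzyl alcohols, with styrenes and other electron-rich alkenes to chromans. Ring C of unit 2 closes in the [4+2] sense; seen stepwise, the C–O bond forms by 6-endo-trig attack of oxygen on the benzylic cation. The one new stereocentre, C2 (S) of unit 2, is set by the chiral anion, which differentiates the faces of the styrene at the C–O bond-forming stage, while unit 1 is too remote to help or hinder. Regiochemistry follows alkene polarity, and because only the oxygen beside the hydroxymethyl group is free, the 8-linked chroman is the only ring that can form. The step needs chemoselectivity for the styrene over electron-rich arene positions of a second molecule, which the excess of 18, dilution, low temperature and the two methide-stabilising benzyloxy groups should secure.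

Step 12
Reactants: 20 (2R,3S)-5,7-bis(benzyloxy)-3-[(2S)-5,7-bis(benzyloxy)-2-(4-methoxyphenyl)chroman-8-yl]-2-[4-(benzyloxy)phenyl]chroman-4-one
Product: 21 (2R,3S)-5,7-bis(benzyloxy)-3-[(2S)-5,7-bis(benzyloxy)-4-hydroxy-2-(4-methoxyphenyl)chroman-8-yl]-2-[4-(benzyloxy)phenyl]chroman-4-one
Conditions: DDQ (1.5 equiv), CH2Cl2/H2O (18:1), 0 → 23 °C
Reagents that add atoms: water, O
Why: Benzylic oxidation by hydride abstraction; C4 of unit 2 is a CH2 on a ring with three oxygen donors and the cation is captured by water, as known for the C4 functionalisation of benzylated 5,7-dioxygenated flavan-3-ols. The C4 configuration (a mixture of epimers is expected) is irrelevant.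

Step 13
Reactants: 21 (2R,3S)-5,7-bis(benzyloxy)-3-[(2S)-5,7-bis(benzyloxy)-4-hydroxy-2-(4-methoxyphenyl)chroman-8-yl]-2-[4-(benzyloxy)phenyl]chroman-4-one
Product: 22 (2R,3S)-5,7-bis(benzyloxy)-3-[(2S)-5,7-bis(benzyloxy)-2-(4-methoxyphenyl)-4-oxochroman-8-yl]-2-[4-(benzyloxy)phenyl]chroman-4-one
Conditions: Dess–Martin periodinane (1.5 equiv), NaHCO3, CH2Cl2, 0 → 23 °C
Reagents that add atoms: none
Why: Dess–Martin oxidation of the secondary benzylic alcohol to the aryl ketone under buffered conditions that neither epimerise nor open either flavanone.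

Step 14
Reactants: 22 (2R,3S)-5,7-bis(benzyloxy)-3-[(2S)-5,7-bis(benzyloxy)-2-(4-methoxyphenyl)-4-oxochroman-8-yl]-2-[4-(benzyloxy)phenyl]chroman-4-one
Product: 23 (2R,3S)-5,7-dihydroxy-3-[(2S)-5,7-dihydroxy-2-(4-methoxyphenyl)-4-oxochroman-8-yl]-2-(4-hydroxyphenyl)chroman-4-one
Conditions: H2 (1 atm), 10% Pd/C, EtOAc/MeOH, 23 °C
Reagents that add atoms: none
Why: Hydrogenolysis of the five benzyl ethers; the methyl ether and both ketones are inert and the benzylic C2–O bonds of flavanones are cleaved much more slowly than O-benzyl groups, so the reaction is stopped at full debenzylation.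

## Compound list

1 | 1-(2,4,6-trihydroxyphenyl)ethanone | CC(=O)c1c(O)cc(O)cc1O | starting material
2 | 1-[2,4-bis(benzyloxy)-6-hydroxyphenyl]ethanone | CC(=O)c1c(O)cc(OCc2ccccc2)cc1OCc1ccccc1 | intermediate
3 | dilithium 3,5-bis(benzyloxy)-2-(1-oxidoethenyl)phenolate (dianion of 2) | [Li+].[Li+].C=C([O-])c1c([O-])cc(OCc2ccccc2)cc1OCc1ccccc1 | intermediate
4 | tert-butyl 3-[2,4-bis(benzyloxy)-6-hydroxyphenyl]-3-oxopropanoate | CC(C)(C)OC(=O)CC(=O)c1c(O)cc(OCc2ccccc2)cc1OCc1ccccc1 | intermediate
5 | 4-(benzyloxy)benzaldehyde | O=Cc1ccc(OCc2ccccc2)cc1 | starting material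
6 | tert-butyl 2-[2,4-bis(benzyloxy)-6-hydroxybenzoyl]-3-[4-(benzyloxy)phenyl]prop-2-enoate (E/Z mixture) | CC(C)(C)OC(=O)C(=Cc1ccc(OCc2ccccc2)cc1)C(=O)c1c(O)cc(OCc2ccccc2)cc1OCc1ccccc1 | intermediate
7 | tert-butyl (2R)-5,7-bis(benzyloxy)-2-[4-(benzyloxy)phenyl]-4-oxochromane-3-carboxylate (C3 epimers and enol) | CC(C)(C)OC(=O)C1C(=O)c2c(OCc3ccccc3)cc(OCc3ccccc3)cc2O[C@H]1c1ccc(OCc2ccccc2)cc1 | intermediate
8 | 3,5-bis(benzyloxy)phenol | Oc1cc(OCc2ccccc2)cc(OCc2ccccc2)c1 | starting material
9 | 1,3-bis(benzyloxy)-5-(methoxymethoxy)benzene | COCOc1cc(OCc2ccccc2)cc(OCc2ccccc2)c1 | intermediate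
10 | [2,4-bis(benzyloxy)-6-(methoxymethoxy)phenyl]lithium | [Li]c1c(OCOC)cc(OCc2ccccc2)cc1OCc1ccccc1 | intermediate
11 | tributyl[2,4-bis(benzyloxy)-6-(methoxymethoxy)phenyl]stannane | CCCC[Sn](CCCC)(CCCC)c1c(OCOC)cc(OCc2ccccc2)cc1OCc1ccccc1 | intermediate
12 | [2,4-bis(benzyloxy)-6-(methoxymethoxy)phenyl]lead triacetate | CC(=O)O[Pb](OC(C)=O)(OC(C)=O)c1c(OCOC)cc(OCc2ccccc2)cc1OCc1ccccc1 | intermediate
13 | tert-butyl (2S,3R)-5,7-bis(benzyloxy)-3-[2,4-bis(benzyloxy)-6-(methoxymethoxy)phenyl]-2-[4-(benzyloxy)phenyl]-4-oxochromane-3-carboxylate | COCOc1cc(OCc2ccccc2)cc(OCc2ccccc2)c1[C@]1(C(=O)OC(C)(C)C)C(=O)c2c(OCc3ccccc3)cc(OCc3ccccc3)cc2O[C@H]1c1ccc(OCc2ccccc2)cc1 | intermediate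
14 | (2S,3R)-5,7-bis(benzyloxy)-3-[2,4-bis(benzyloxy)-6-hydroxyphenyl]-2-[4-(benzyloxy)phenyl]-4-oxochromane-3-carboxylic acid | Oc1cc(OCc2ccccc2)cc(OCc2ccccc2)c1[C@]1(C(=O)O)C(=O)c2c(OCc3ccccc3)cc(OCc3ccccc3)cc2O[C@H]1c1ccc(OCc2ccccc2)cc1 | intermediate
15 | (2R,3S)-5,7-bis(benzyloxy)-3-[2,4-bis(benzyloxy)-6-hydroxyphenyl]-2-[4-(benzyloxy)phenyl]chroman-4-one | Oc1cc(OCc2ccccc2)cc(OCc2ccccc2)c1[C@@H]1C(=O)c2c(OCc3ccccc3)cc(OCc3ccccc3)cc2O[C@H]1c1ccc(OCc2ccccc2)cc1 | intermediate
16 | (2R,3S)-5,7-bis(benzyloxy)-3-[5,7-bis(benzyloxy)-2-phenyl-4H-1,3,2-benzodioxaborinin-8-yl]-2-[4-(benzyloxy)phenyl]chroman-4-one | B1(c2ccccc2)OCc2c(OCc3ccccc3)cc(OCc3ccccc3)c([C@@H]3C(=O)c4c(OCc5ccccc5)cc(OCc5ccccc5)cc4O[C@H]3c3ccc(OCc4ccccc4)cc3)c2O1 | intermediate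
17 | (2R,3S)-5,7-bis(benzyloxy)-3-[4,6-bis(benzyloxy)-2-hydroxy-3-(hydroxymethyl)phenyl]-2-[4-(benzyloxy)phenyl]chroman-4-one | OCc1c(OCc2ccccc2)cc(OCc2ccccc2)c([C@@H]2C(=O)c3c(OCc4ccccc4)cc(OCc4ccccc4)cc3O[C@H]2c2ccc(OCc3ccccc3)cc2)c1O | intermediate
18 | 4-methoxystyrene (1-ethenyl-4-methoxybenzene) | C=Cc1ccc(OC)cc1 | starting material
19 | (2R,3S)-5,7-bis(benzyloxy)-3-[2,4-bis(benzyloxy)-5-methylidene-6-oxocyclohexa-1,3-dien-1-yl]-2-[4-(benzyloxy)phenyl]chroman-4-one (ortho-quinone methide) | C=C1C(OCc2ccccc2)=CC(OCc2ccccc2)=C([C@@H]2C(=O)c3c(OCc4ccccc4)cc(OCc4ccccc4)cc3O[C@H]2c2ccc(OCc3ccccc3)cc2)C1=O | intermediate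
20 | (2R,3S)-5,7-bis(benzyloxy)-3-[(2S)-5,7-bis(benzyloxy)-2-(4-methoxyphenyl)chroman-8-yl]-2-[4-(benzyloxy)phenyl]chroman-4-one | COc1ccc([C@@H]2CCc3c(OCc4ccccc4)cc(OCc4ccccc4)c([C@@H]4C(=O)c5c(OCc6ccccc6)cc(OCc6ccccc6)cc5O[C@H]4c4ccc(OCc5ccccc5)cc4)c3O2)cc1 | intermediate
21 | (2R,3S)-5,7-bis(benzyloxy)-3-[(2S)-5,7-bis(benzyloxy)-4-hydroxy-2-(4-methoxyphenyl)chroman-8-yl]-2-[4-(benzyloxy)phenyl]chroman-4-one (C4 epimers of unit 2) | COc1ccc([C@@H]2CC(O)c3c(OCc4ccccc4)cc(OCc4ccccc4)c([C@@H]4C(=O)c5c(OCc6ccccc6)cc(OCc6ccccc6)cc5O[C@H]4c4ccc(OCc5ccccc5)cc4)c3O2)cc1 | intermediate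
22 | (2R,3S)-5,7-bis(benzyloxy)-3-[(2S)-5,7-bis(benzyloxy)-2-(4-methoxyphenyl)-4-oxochroman-8-yl]-2-[4-(benzyloxy)phenyl]chroman-4-one | COc1ccc([C@@H]2CC(=O)c3c(OCc4ccccc4)cc(OCc4ccccc4)c([C@@H]4C(=O)c5c(OCc6ccccc6)cc(OCc6ccccc6)cc5O[C@H]4c4ccc(OCc5ccccc5)cc4)c3O2)cc1 | intermediate
23 | (2R,3S)-5,7-dihydroxy-3-[(2S)-5,7-dihydroxy-2-(4-methoxyphenyl)-4-oxochroman-8-yl]-2-(4-hydroxyphenyl)chroman-4-one | COc1ccc([C@@H]2CC(=O)c3c(O)cc(O)c([C@@H]4C(=O)c5c(O)cc(O)cc5O[C@H]4c4ccc(O)cc4)c3O2)cc1 | target

## Step count and least certain steps

Total: 14 steps. Longest linear sequence: 12 steps (steps 1–4 and 7–14, from 1). The aryl arm (steps 5–6, from 8) joins at step 7.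

**Step 11 (key step).** The most likely failure is weak facial discrimination, because the methide carbon carries no substituent and the stereocentre forms at the far end of the alkene. Capture of the quinone methide by electron-rich arene positions of a second molecule and acid-induced re-ionisation of the new benzylic C–O bond are further risks. The fallback sets out from 16. Heating 16 with 18 in toluene at about 120 °C in a sealed tube releases 19 from the dioxaborinine without acid. The uncatalysed cycloaddition should give 20 together with its epimer at C2 of unit 2, the (2R)-flavan F1. The two are diastereomers because of unit 1 and are separated by chromatography, so the route is rejoined at 20.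

**Step 7.** Ligand coupling at the congested carbon may be slow. That would leave time for pyridine-mediated ring opening of the still enolisable ester (retro-oxa-Michael) and erosion of C2, or for loss of the lead group from 12 by protonation. A small erosion is purged later, since the minor enantiomer of unit 1 becomes a diastereomer at 20. The fallback sets out from 2 and 11 and gives up catalyst control of unit 1:
- 2 is condensed with DMF dimethyl acetal to the enaminone F2, which I2 cyclises to the 3-iodochromone F3.
- Stille coupling of F3 with 11 (Pd(PPh3)4, CuI, CsF, DMF) gives the isoflavone F4.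
- Copper-catalysed conjugate addition of 4-(benzyloxy)phenylmagnesium bromide (CuBr·SMe2, Me3SiCl, THF) and equilibration give the racemic trans flavanone F5.
- HCl in methanol removes the methoxymethyl group and the route is rejoined at 15, as the racemate.
- Steps 9–11 then give 20 together with the diastereomer of antipodal unit 1, F6, which is removed by chromatography.

**Step 4.** Enantioselectivity may be low because the 4-benzyloxy group makes the alkylidene less electrophilic, because some ring closure may already occur under the amine of step 3, or because the addition partly reverses. The fallback sets out from 2. The enaminone F2 (as above) is closed with HCl to the chromone F7. Conjugate addition of 4-(benzyloxy)phenylboronic acid, catalysed by Pd(OCOCF3)2 with the enantiomer of t-BuPyOx that gives the 2R series (NH4PF6, H2O, 1,2-dichloroethane, 60 °C), gives the (2R)-flavanone F8. Kinetic enolisation with LiN(SiMe3)2 at −78 °C and C-acylation with Boc2O rejoin the route at 7.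

**Step 12.** The C4 cation may lose a proton to give the 2H-chromene before water captures it. Hydride abstraction at C2 of unit 2 (a 4-methoxybenzylic ether) and over-oxidation are further risks. The fallback sets out from 20. The dehydrogenation is run on purpose with DDQ in dry benzene to give the 2H-chromene F9. Mukaiyama hydration (Co(acac)2, PhSiH3, O2, i-PrOH) then places the hydroxyl at the benzylic C4 by hydrogen-atom transfer to C3, and the route is rejoined at 21.

**Step 9.** Borate formation at the hindered phenol may be slow. That would allow acid-promoted, undirected hydroxymethylation and diarylmethane formation at the free position between the two benzyloxy groups. The fallback sets out from 15. Ortho-formylation through the magnesium phenoxide (MgCl2, Et3N, (CH2O)n, MeCN, 60 °C, short reaction time because of the base) gives the salicylaldehyde F10. NaBH4 at −20 °C reduces the aldehyde in preference to the hindered ketone, and the route is rejoined at 17.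

## Further compounds

F1 | step 11 | (2R,3S)-5,7-bis(benzyloxy)-3-[(2R)-5,7-bis(benzyloxy)-2-(4-methoxyphenyl)chroman-8-yl]-2-[4-(benzyloxy)phenyl]chroman-4-one | COc1ccc([C@H]2CCc3c(OCc4ccccc4)cc(OCc4ccccc4)c([C@@H]4C(=O)c5c(OCc6ccccc6)cc(OCc6ccccc6)cc5O[C@H]4c4ccc(OCc5ccccc5)cc4)c3O2)cc1
F2 | step 7 | (E)-1-[2,4-bis(benzyloxy)-6-hydroxyphenyl]-3-(dimethylamino)prop-2-en-1-one | CN(C)/C=C/C(=O)c1c(O)cc(OCc2ccccc2)cc1OCc1ccccc1
F3 | step 7 | 5,7-bis(benzyloxy)-3-iodo-4H-chromen-4-one | O=c1c(I)coc2cc(OCc3ccccc3)cc(OCc3ccccc3)c12
F4 | step 7 | 5,7-bis(benzyloxy)-3-[2,4-bis(benzyloxy)-6-(methoxymethoxy)phenyl]-4H-chromen-4-one | COCOc1cc(OCc2ccccc2)cc(OCc2ccccc2)c1-c1coc2cc(OCc3ccccc3)cc(OCc3ccccc3)c2c1=O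
F5 | step 7 | rac-(2R,3S)-5,7-bis(benzyloxy)-3-[2,4-bis(benzyloxy)-6-(methoxymethoxy)phenyl]-2-[4-(benzyloxy)phenyl]chroman-4-one (racemate, one enantiomer drawn) | COCOc1cc(OCc2ccccc2)cc(OCc2ccccc2)c1[C@@H]1C(=O)c2c(OCc3ccccc3)cc(OCc3ccccc3)cc2O[C@H]1c1ccc(OCc2ccccc2)cc1
F6 | step 7 | (2S,3R)-5,7-bis(benzyloxy)-3-[(2S)-5,7-bis(benzyloxy)-2-(4-methoxyphenyl)chroman-8-yl]-2-[4-(benzyloxy)phenyl]chroman-4-one | COc1ccc([C@@H]2CCc3c(OCc4ccccc4)cc(OCc4ccccc4)c([C@H]4C(=O)c5c(OCc6ccccc6)cc(OCc6ccccc6)cc5O[C@@H]4c4ccc(OCc5ccccc5)cc4)c3O2)cc1
F7 | step 4 | 5,7-bis(benzyloxy)-4H-chromen-4-one | O=c1ccoc2cc(OCc3ccccc3)cc(OCc3ccccc3)c12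
F8 | step 4 | (2R)-5,7-bis(benzyloxy)-2-[4-(benzyloxy)phenyl]chroman-4-one | O=C1C[C@@H](Oc2cc(OCc3ccccc3)cc(OCc3ccccc3)c12)c1ccc(OCc2ccccc2)cc1
F9 | step 12 | (2R,3S)-5,7-bis(benzyloxy)-3-[(2S)-5,7-bis(benzyloxy)-2-(4-methoxyphenyl)-2H-chromen-8-yl]-2-[4-(benzyloxy)phenyl]chroman-4-one | COc1ccc([C@@H]2C=Cc3c(OCc4ccccc4)cc(OCc4ccccc4)c([C@@H]4C(=O)c5c(OCc6ccccc6)cc(OCc6ccccc6)cc5O[C@H]4c4ccc(OCc5ccccc5)cc4)c3O2)cc1
F10 | step 9 | (2R,3S)-5,7-bis(benzyloxy)-3-[4,6-bis(benzyloxy)-3-formyl-2-hydroxyphenyl]-2-[4-(benzyloxy)phenyl]chroman-4-one | O=Cc1c(OCc2ccccc2)cc(OCc2ccccc2)c([C@@H]2C(=O)c3c(OCc4ccccc4)cc(OCc4ccccc4)cc3O[C@H]2c2ccc(OCc3ccccc3)cc2)c1O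
A1 | alternative 1 | (E)-2-[4-(benzyloxy)-2,6-bis(methoxymethoxy)phenyl]-3-[4-(benzyloxy)phenyl]prop-2-enoic acid | OC(=O)/C(=C/c1ccc(OCc2ccccc2)cc1)c1c(OCOC)cc(OCc2ccccc2)cc1OCOC
A2 | alternative 1 | 3,5-bis(benzyloxy)-2-(trimethylsilyl)phenyl trifluoromethanesulfonate | C[Si](C)(C)c1c(OS(=O)(=O)C(F)(F)F)cc(OCc2ccccc2)cc1OCc1ccccc1
A3 | alternative 1 | (E)-1-[2,4-bis(benzyloxy)-6-hydroxyphenyl]-2-[4-(benzyloxy)-2,6-bis(methoxymethoxy)phenyl]-3-[4-(benzyloxy)phenyl]prop-2-en-1-one | O=C(c1c(O)cc(OCc2ccccc2)cc1OCc1ccccc1)/C(=C/c1ccc(OCc2ccccc2)cc1)c1c(OCOC)cc(OCc2ccccc2)cc1OCOC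
A4 | alternative 2 | (2S)-5,7-bis(benzyloxy)-2-[4-(benzyloxy)phenyl]-3-{[tri(propan-2-yl)silyl]oxyethynyl}-2H-chromene | CC(C)[Si](C(C)C)(C(C)C)OC#CC1=Cc2c(OCc3ccccc3)cc(OCc3ccccc3)cc2O[C@H]1c1ccc(OCc2ccccc2)cc1
A5 | alternative 2 | 3-ethoxycyclobut-2-en-1-one | CCOC1=CC(=O)C1
A6 | alternative 2 | 2-{(2S)-5,7-bis(benzyloxy)-2-[4-(benzyloxy)phenyl]-2H-chromen-3-yl}-5-ethoxy-3-{[tri(propan-2-yl)silyl]oxy}phenol | CCOc1cc(O)c(C2=Cc3c(OCc4ccccc4)cc(OCc4ccccc4)cc3O[C@H]2c2ccc(OCc3ccccc3)cc2)c(O[Si](C(C)C)(C(C)C)C(C)C)c1
A7 | alternative 3 | [4-(benzyloxy)-2,6-bis(methoxymethoxy)phenyl]acetaldehyde | O=CCc1c(OCOC)cc(OCc2ccccc2)cc1OCOC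
A8 | alternative 3 | 3,5-bis(benzyloxy)-2-[(4-methylbenzenesulfonyl)methyl]phenol | Cc1ccc(cc1)S(=O)(=O)Cc1c(O)cc(OCc2ccccc2)cc1OCc1ccccc1
A9 | alternative 3 | (3S)-5,7-bis(benzyloxy)-3-[4-(benzyloxy)-2,6-bis(methoxymethoxy)phenyl]chroman-2-ol (C2 anomers) | COCOc1cc(OCc2ccccc2)cc(OCOC)c1[C@@H]1Cc2c(OCc3ccccc3)cc(OCc3ccccc3)cc2OC1O
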